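## The problem

The target is a flavonol: benzene ring A is fused through C4a–C8a to the 4-pyranone ring C, which carries the 3,4-dimethoxyphenyl ring B at C2, a free hydroxyl at C3 and the carbonyl at C4, while ring A bears a single substituent, the prenyl ether at C7. There is no stereocentre and no alkene geometry to set, so the task is one of chemoselectivity and of the order in which bonds are made. The prenyl aryl ether is the fragile group: acid ionises it, hydrogenation and electrophilic oxidants attack its alkene, zerovalent palladium can cleave it, and strong heating invites Claisen rearrangement. The usual acid cyclodehydration to flavones is therefore unattractive once the prenyl group is in place. The C3 hydroxyl belongs to an enol whose anion is oxidised by air, so it is best kept masked until the last step. The feature that opens the key step is that O1 is bonded to C8a, which is ortho to C4a and hence to the C4 carbonyl: in an open 1,3-diketone (C2–C3–C4) a fluoride at that carbon is activated for addition–elimination, and the enol oxygen on C2 is placed for a six-membered closure. The C7 oxygen is meta to C8a and does not donate into the site of attack. The central carbon of the same diketone (future C3) is its most nucleophilic position, which is where the C3 oxygen can be introduced before the ring is closed.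

## Retrosynthesis

**Target 9 to benzoate 8.** The C3 O–H is traced back to a benzoate ester, so the only bond cut is the acyl–oxygen bond. A free C3 oxygen during ring closure would be an internal competitor, able to close a five-membered ring onto C8a, and an oxidisable enolate. The benzoate is also what the oxygenation step delivers, so it costs no extra step to install. The forward reaction needs only a mild basic methanolysis, which the prenyl ether tolerates.

**Benzoate 8 to diketone 7.** Ring C is opened at O1–C8a, giving the acyclic 2-benzoyloxy-1,3-diketone 7 with fluorine on the future C8a. The neighbouring cut at O1–C2 is the classical cyclodehydration of an ortho-hydroxyaryl diketone; it needs acid, and it needs a free ortho phenol kept distinct from the C7 oxygen. The O1–C8a cut runs under base only and draws ring A from a fluoroarene that already has the correct 1,2,4-pattern. The precursor has no heterocycle and all its carbons are in place. The forward step must deliver O-arylation through the correct enolate oxygen without disturbing the ester.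

**Diketone 7 to diketone 5 and dibenzoyl peroxide 6.** The C3–O bond is cut. The central carbon of 5 is its only strongly nucleophilic carbon, and 6 is an electrophilic oxygen source that is inert towards the isolated prenyl alkene at room temperature. Carrying the oxygen from the start as an α-alkoxy ketone would make the preceding C–C bond formation slower and more hindered. The forward reaction asks for mono-oxygenation at carbon.

**Diketone 5 to ketone 3 and acid chloride 4.** The bond between the central carbon and the ring B carbonyl is cut, a Claisen-type acylation of the methyl ketone enolate of 3 by 3,4-dimethoxybenzoyl chloride 4. The reversed pairing, a ring B methyl ketone enolate with a ring A acyl donor, would require that acyl donor to be prepared first. The chosen polarity uses two catalogue compounds. An acid chloride is preferred over an ester as acyl donor because no alkoxide is liberated next to an activated aryl fluoride and the reaction runs at low temperature.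

**Ketone 3 to phenol 1 and prenyl bromide 2.** The prenyl O–C bond is cut (Williamson ether synthesis). The ether is installed first because every later step is basic or neutral, and a free phenoxide on ring A would deactivate the fluoride displacement.

## Roads not taken

Alternative 1: This plan cuts C4a–C4 and C4–C3 and takes C4 from carbon monoxide. Pd(dba)2 with Xantphos (zerovalent palladium) and base would couple 2-fluoro-1-iodo-4-[(3-methylbut-2-en-1-yl)oxy]benzene A2, carbon monoxide and the enolate of 1-(3,4-dimethoxyphenyl)-2-[(4-methoxybenzyl)oxy]ethan-1-one A3. The product would be the 2-fluoroaryl diketone 1-(3,4-dimethoxyphenyl)-3-[2-fluoro-4-(prenyloxy)phenyl]-2-[(4-methoxybenzyl)oxy]propane-1,3-dione A1, and A1 would then undergo the same fluoride displacement.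

- Merits: it is convergent, and the C3 oxygen is an ether from the outset. No peroxide step is needed. The ether cannot migrate or be lost under the basic ring closure, and in that respect A1 is a better cyclisation substrate than the benzoate 7.
- Weak points: zerovalent palladium can ionise the aryl prenyl ether of A2 to a π-allyl complex. The nucleophile from A3 is a hindered, oxygen-substituted enolate, not the simple methyl ketone enolate for which carbonylative arylation is best established, and direct arylation without uptake of carbon monoxide competes. A2 and A3 must both be prepared. The 4-methoxybenzyl group must finally leave under oxidative or acidic conditions in the presence of the prenyl ether and an electron-rich flavonol.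
- Comparison: against the more robust C3 protecting group of A1, the chosen plan offers a two-step, metal-free access to the diketone and a deprotection that is only mildly basic.

Alternative 2: This plan cuts C5–C6 and C7–C8 and builds ring A. The ketene acetal 1,1-bis(trimethylsilyloxy)ethene A6 would add across the 2-pyrone diene of 2-(3,4-dimethoxyphenyl)-3-[(4-methoxybenzyl)oxy]-4H,7H-pyrano[4,3-b]pyran-4,7-dione A5. The bridged adduct would lose CO2 and trimethylsilanol, and the product would be 2-(3,4-dimethoxyphenyl)-3-[(4-methoxybenzyl)oxy]-7-(trimethylsilyloxy)-4H-chromen-4-one A4, in which ring A is aromatic and C7 carries a silyloxy group.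

- Merits: the C7 oxygen is placed by the polarity of the two partners A5 and A6, ring C with its C3 oxygen is already in hand, and no fluoride or SNAr activation is needed. The approach would be valuable for ring A patterns that cannot be bought.
- Weak points: for this target it constructs a benzene ring that is commercially available with the right substitution. A5 is a bis-pyranone more elaborate than any intermediate of the chosen route and has no short preparation. Its 4-pyranone is a second electrophile towards A6. From A4, silyl cleavage, prenylation and removal of the 4-methoxybenzyl group would still follow.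
- Comparison: it is longer in every respect, and its one advantage, generality in ring A, is not needed here.

Alternative 3: This plan cuts C8–C8a and C6–C7. Photolysis of the diazo ketone 3-(benzyloxy)-6-(2-diazoacetyl)-2-(3,4-dimethoxyphenyl)-5-ethenyl-4H-pyran-4-one A8 would trigger a Wolff rearrangement to a ketene held cis to the vinyl group across C8a=C4a. A 6π electrocyclisation and tautomerisation would follow, and the product would be the phenol 3-(benzyloxy)-2-(3,4-dimethoxyphenyl)-7-hydroxy-4H-chromen-4-one A7, ready for prenylation at the C7 oxygen.

- Merits: one neutral step forms ring A, and in A7 the 7-hydroxyl is placed unambiguously and is free for prenylation. The pyranone ring of A8 enforces the reactive triene geometry.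
- Weak points: A8 is a fully substituted 4-pyranone with adjacent vinyl and diazoacetyl groups and needs a long preparation. 4-Pyranones have photochemistry of their own in the same spectral region. After prenylation of A7 the benzyl ether cannot be removed cleanly, because hydrogenolysis reduces the prenyl alkene and Lewis acids cleave the prenyl ether.
- Comparison: the chosen plan buys ring A, avoids diazo compounds and photochemistry, and carries a protecting group that leaves under conditions harmless to the prenyl ether. Alternative 3 is the more elegant ring construction, but it offers nothing this target requires.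

Key step: step 4

Assumption: diketones 5 and 7 are named and drawn as diketo tautomers although 5 will exist largely as its chelated enol; 7 is racemic at its central carbon, which is of no consequence because that carbon becomes sp2 in step 4.

## Route

Step 1
Reactants: 1 2-fluoro-4-hydroxyacetophenone; 2 prenyl bromide (1-bromo-3-methylbut-2-ene)
Product: 3 1-{2-fluoro-4-[(3-methylbut-2-en-1-yl)oxy]phenyl}ethan-1-one
Conditions: K2CO3 (1.5 equiv), acetone, reflux
Reagents that add atoms: prenyl bromide (2), CC(C)=CCBr
Why: Williamson ether synthesis: the phenol, acidified by the para acetyl group, is deprotonated by carbonate and alkylated at oxygen by the primary allylic bromide in an SN2 reaction. Carbonate does not enolise the methyl ketone, and at this temperature the phenoxide should not displace fluoride from a second molecule.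

Step 2
Reactants: 3 1-{2-fluoro-4-[(3-methylbut-2-en-1-yl)oxy]phenyl}ethan-1-one; 4 3,4-dimethoxybenzoyl chloride
Product: 5 1-(3,4-dimethoxyphenyl)-3-{2-fluoro-4-[(3-methylbut-2-en-1-yl)oxy]phenyl}propane-1,3-dione
Conditions: LiN(SiMe3)2 (2.2 equiv), THF, −78 °C; then 4, −78 to 0 °C; aq. NH4Cl
Reagents that add atoms: 3,4-dimethoxybenzoyl chloride (4), COc1ccc(C(=O)Cl)cc1OC
Why: Claisen-type C-acylation of a lithium ketone enolate by an acid chloride: the first equivalent of base forms the methyl ketone enolate and the second deprotonates the more acidic diketone as it forms, which suppresses proton exchange and a second acylation. No alkoxide is released and the chelated lithium diketonate should not attack the C–F bond at these temperatures.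

Step 3
Reactants: 5 1-(3,4-dimethoxyphenyl)-3-{2-fluoro-4-[(3-methylbut-2-en-1-yl)oxy]phenyl}propane-1,3-dione; 6 dibenzoyl peroxide
Product: 7 1-(3,4-dimethoxyphenyl)-3-{2-fluoro-4-[(3-methylbut-2-en-1-yl)oxy]phenyl}-1,3-dioxopropan-2-yl benzoate (racemic)
Conditions: (PhCO2)2 (1.1 equiv), aq. K2CO3, Bu4NHSO4 (cat.), CH2Cl2, 0 °C to rt
Reagents that add atoms: dibenzoyl peroxide (6), O=C(OOC(=O)c1ccccc1)c1ccccc1
Why: Electrophilic α-benzoyloxylation of a 1,3-diketone enolate under phase transfer: the ammonium diketonate attacks a peroxide oxygen with benzoate as leaving group, a known transformation of dibenzoylmethanes on the way to flavonols. The central carbon is the only nucleophilic carbon, and a diacyl peroxide at room temperature should neither epoxidise nor add radicals to the prenyl alkene. The new stereocentre forms as a racemate and is erased in step 4.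

Step 4
Reactants: 7 1-(3,4-dimethoxyphenyl)-3-{2-fluoro-4-[(3-methylbut-2-en-1-yl)oxy]phenyl}-1,3-dioxopropan-2-yl benzoate
Product: 8 2-(3,4-dimethoxyphenyl)-7-[(3-methylbut-2-en-1-yl)oxy]-4-oxo-4H-chromen-3-yl benzoate
Conditions: K2CO3 (2 equiv, anhydrous), dry DMF, 70 °C, N2
Reagents that add atoms: none
Why: Carbonate removes the proton between the two carbonyls of 7, made more acidic by the benzoyloxy group, and the stereocentre disappears in the potassium enolate. The enolate oxygen on the 3,4-dimethoxybenzoyl side adds to the fluorine-bearing carbon (future C8a) to give a Meisenheimer anion delocalised through C4a onto the C4 carbonyl, and loss of fluoride restores ring A and completes the 4-pyranone (addition–elimination SNAr). The closest known reaction type is the base-mediated cyclisation of 1-(2-halophenyl)-1,3-diketones to flavones by intramolecular O-arylation. Ring C closes as a six-membered ring through O1–C8a, formally a 6-endo-trig conjugate addition–elimination with respect to the C4a=C8a bond conjugated to C4=O. No stereocentre is formed and the product is planar. The step needs O- over C-arylation and six- over five-membered closure: attack through C3 or through the C4 oxygen would require a four-membered ring, and the benzoate keeps the C3 oxygen from closing a benzofuranone, which is why water is excluded. Fluoride is chosen because addition is rate-limiting and fluorine accelerates it most; DMF and the potassium counter-ion loosen the chelated U-shaped diketonate so that the rotamer able to reach C8a is populated, and the C7 ether, being meta to C8a, does not oppose the attack.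

Step 5
Reactants: 8 2-(3,4-dimethoxyphenyl)-7-[(3-methylbut-2-en-1-yl)oxy]-4-oxo-4H-chromen-3-yl benzoate
Product: 9 2-(3,4-dimethoxyphenyl)-3-hydroxy-7-[(3-methylbut-2-en-1-yl)oxy]-4H-chromen-4-one (target)
Conditions: K2CO3 (0.5 equiv), degassed MeOH–THF, 0 °C to rt, N2; aq. NH4Cl
Reagents that add atoms: none
Why: Base-catalysed transesterification of an enol ester: methoxide attacks the benzoate carbonyl and the stabilised flavonolate is a very good leaving group, so cleavage should occur at or below room temperature without touching the pyranone or the prenyl ether. Exclusion of oxygen protects the flavonolate, and the NH4Cl work-up avoids the strong acid that would endanger the prenyl ether.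

## Compound list

1 | 2-fluoro-4-hydroxyacetophenone | CC(=O)c1ccc(O)cc1F | starting material
2 | prenyl bromide (1-bromo-3-methylbut-2-ene) | CC(C)=CCBr | starting material
3 | 1-{2-fluoro-4-[(3-methylbut-2-en-1-yl)oxy]phenyl}ethan-1-one | CC(C)=CCOc1ccc(C(C)=O)c(F)c1 | intermediate
4 | 3,4-dimethoxybenzoyl chloride | COc1ccc(C(=O)Cl)cc1OC | starting material
5 | 1-(3,4-dimethoxyphenyl)-3-{2-fluoro-4-[(3-methylbut-2-en-1-yl)oxy]phenyl}propane-1,3-dione | CC(C)=CCOc1ccc(C(=O)CC(=O)c2ccc(OC)c(OC)c2)c(F)c1 | intermediate
6 | dibenzoyl peroxide | O=C(OOC(=O)c1ccccc1)c1ccccc1 | starting material
7 | 1-(3,4-dimethoxyphenyl)-3-{2-fluoro-4-[(3-methylbut-2-en-1-yl)oxy]phenyl}-1,3-dioxopropan-2-yl benzoate (racemic) | CC(C)=CCOc1ccc(C(=O)C(OC(=O)c2ccccc2)C(=O)c2ccc(OC)c(OC)c2)c(F)c1 | intermediate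
8 | 2-(3,4-dimethoxyphenyl)-7-[(3-methylbut-2-en-1-yl)oxy]-4-oxo-4H-chromen-3-yl benzoate | COc1ccc(-c2oc3cc(OCC=C(C)C)ccc3c(=O)c2OC(=O)c2ccccc2)cc1OC | intermediate
9 | 2-(3,4-dimethoxyphenyl)-3-hydroxy-7-[(3-methylbut-2-en-1-yl)oxy]-4H-chromen-4-one | COc1ccc(-c2oc3cc(OCC=C(C)C)ccc3c(=O)c2O)cc1OC | target

## Step count and risks

Total step count: 5. Longest linear sequence: 5 steps (1 → 3 → 5 → 7 → 8 → 9).

**Step 4 (key step).** Addition to C8a may be slow, because the activating C4 carbonyl is part of an electron-rich diketonate and receives donation from the para C7 oxygen. On forcing, the benzoyl group may be lost or may shift to the enolate oxygen. Either event frees the C3 oxygen for a five-membered closure onto C8a, or opens the way to retro-Claisen scission. Partial loss of the benzoate after ring closure is harmless, since step 5 removes it anyway.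

Fallback: the fallback sets out from 5, which has no ester and tolerates harsher conditions. Heating 5 with K2CO3 or Cs2CO3 in DMF should close ring C by the same fluoride displacement to give 2-(3,4-dimethoxyphenyl)-7-[(3-methylbut-2-en-1-yl)oxy]-4H-chromen-4-one F1. Deprotonation at C3 with LiN(iPr)2 in THF at −78 °C and trapping with B(OMe)3 would give dimethyl {2-(3,4-dimethoxyphenyl)-7-[(3-methylbut-2-en-1-yl)oxy]-4-oxo-4H-chromen-3-yl}boronate F2. Oxidation of the C–B bond with NaBO3·4H2O in THF–water, which spares the prenyl alkene, returns to the route at 9.

**Step 3.** The enolate may be benzoylated at oxygen by attack at the peroxide carbonyl. The product may also be cleaved in the basic aqueous phase (retro-Claisen), or the peroxide may hydrolyse before it is consumed.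

Fallback: the fallback sets out from 5. Diazo transfer with 4-acetamidobenzenesulfonyl azide and Et3N in MeCN should give 2-diazo-1-(3,4-dimethoxyphenyl)-3-{2-fluoro-4-[(3-methylbut-2-en-1-yl)oxy]phenyl}propane-1,3-dione F3. Rh2(OAc)4-catalysed O–H insertion of the derived carbenoid into benzoic acid in CH2Cl2 installs the benzoyloxy group and returns to the route at 7. The prenyl alkene is out of intramolecular reach, and excess benzoic acid should outcompete intermolecular cyclopropanation.

**Step 2.** Acylation may occur at the enolate oxygen, or the diketonate may be acylated a second time. Proton transfer between product and unreacted enolate may stall the conversion.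

Fallback: the fallback sets out from 3. Aldol addition of its lithium enolate (LiN(iPr)2, THF, −78 °C) to 3,4-dimethoxybenzaldehyde should give 3-(3,4-dimethoxyphenyl)-1-{2-fluoro-4-[(3-methylbut-2-en-1-yl)oxy]phenyl}-3-hydroxypropan-1-one F4 as a racemate. Oxidation of the secondary alcohol with Dess–Martin periodinane in CH2Cl2 returns to the route at 5.

## Further compounds

F1 | step 4 | 2-(3,4-dimethoxyphenyl)-7-[(3-methylbut-2-en-1-yl)oxy]-4H-chromen-4-one | COc1ccc(-c2cc(=O)c3ccc(OCC=C(C)C)cc3o2)cc1OC
F2 | step 4 | dimethyl {2-(3,4-dimethoxyphenyl)-7-[(3-methylbut-2-en-1-yl)oxy]-4-oxo-4H-chromen-3-yl}boronate | COB(OC)c1c(-c2ccc(OC)c(OC)c2)oc2cc(OCC=C(C)C)ccc2c1=O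
F3 | step 3 | 2-diazo-1-(3,4-dimethoxyphenyl)-3-{2-fluoro-4-[(3-methylbut-2-en-1-yl)oxy]phenyl}propane-1,3-dione | CC(C)=CCOc1ccc(C(=O)C(=[N+]=[N-])C(=O)c2ccc(OC)c(OC)c2)c(F)c1
F4 | step 2 | 3-(3,4-dimethoxyphenyl)-1-{2-fluoro-4-[(3-methylbut-2-en-1-yl)oxy]phenyl}-3-hydroxypropan-1-one (racemic) | CC(C)=CCOc1ccc(C(=O)CC(O)c2ccc(OC)c(OC)c2)c(F)c1
A1 | alternative 1 | 1-(3,4-dimethoxyphenyl)-3-[2-fluoro-4-(prenyloxy)phenyl]-2-[(4-methoxybenzyl)oxy]propane-1,3-dione (racemic) | CC(C)=CCOc1ccc(C(=O)C(OCc2ccc(OC)cc2)C(=O)c2ccc(OC)c(OC)c2)c(F)c1
A2 | alternative 1 | 2-fluoro-1-iodo-4-[(3-methylbut-2-en-1-yl)oxy]benzene | CC(C)=CCOc1ccc(I)c(F)c1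
A3 | alternative 1 | 1-(3,4-dimethoxyphenyl)-2-[(4-methoxybenzyl)oxy]ethan-1-one | COc1ccc(COCC(=O)c2ccc(OC)c(OC)c2)cc1
A4 | alternative 2 | 2-(3,4-dimethoxyphenyl)-3-[(4-methoxybenzyl)oxy]-7-(trimethylsilyloxy)-4H-chromen-4-one | COc1ccc(-c2oc3cc(O[Si](C)(C)C)ccc3c(=O)c2OCc2ccc(OC)cc2)cc1OC
A5 | alternative 2 | 2-(3,4-dimethoxyphenyl)-3-[(4-methoxybenzyl)oxy]-4H,7H-pyrano[4,3-b]pyran-4,7-dione | COc1ccc(cc1OC)C1=C(OCc2ccc(OC)cc2)C(=O)C2=COC(=O)C=C2O1
A6 | alternative 2 | 1,1-bis(trimethylsilyloxy)ethene | C=C(O[Si](C)(C)C)O[Si](C)(C)C
A7 | alternative 3 | 3-(benzyloxy)-2-(3,4-dimethoxyphenyl)-7-hydroxy-4H-chromen-4-one | COc1ccc(-c2oc3cc(O)ccc3c(=O)c2OCc2ccccc2)cc1OC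
A8 | alternative 3 | 3-(benzyloxy)-6-(2-diazoacetyl)-2-(3,4-dimethoxyphenyl)-5-ethenyl-4H-pyran-4-one | COc1ccc(-c2oc(C(=O)C=[N+]=[N-])c(C=C)c(=O)c2OCc2ccccc2)cc1OC
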